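**Retrosynthetic overview**

1. Target 32 ⇐ chemoselective oxidation at C2 and desilylation ⇐ C8 tiglate installed with inversion (Mitsunobu) ⇐ bicyclic 8S alcohol 28.
2. 28 ⇐ intramolecular Nozaki–Hiyama–Kishi allylation of bromo aldehyde 26: one operation forms C7–C8, closes the ten-membered carbocycle (ring B) onto the lactone (ring A), sets C7 and C8, and creates the exocyclic C11=C13 methylene.
3. Enabling feature: the 3-(bromomethyl)furan-2(5H)-one of ring A. Its allyl unit C13–C11=C7 has the lactone β-carbon C7 as γ-terminus, so SE2′ attack of the C8 aldehyde at C7 pushes the ring double bond out to C11=C13. The two Z-trisubstituted olefins (C3=C4, C1=C10), with C2 held at the carbinol level, fold the chain.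
4. 26 ⇐ NHK alkenylation (C2–C3) of Z-enal 20 (from 4-methyl-5,6-dihydro-2H-pyran-2-one) with Z-vinyl iodide butenolide 16; 16 ⇐ ring-closing metathesis ⇐ syn-selective γ-alkoxyallylboration of (2Z)-3-iodo-2-methylprop-2-enal (sets C5, C6).
5. Ring order: ring A by metathesis (step 9), then ring B by the key step (step 18).

Key step: step 18

Remark on numbering: ring carbons are C1–C10 (C2 ketone, C3=C4 with methyl on C4, C5 hydroxyl, C6 lactone oxygen, C7, C8 ester, C9 methylene, C10 with methyl, C10=C1); C11, C12 and C13 are the lactone α-carbon, carbonyl and exocyclic methylene. In this numbering the target is 5S,6S,7R,8R with Z C1=C10, Z C3=C4 and an E-configured 2-methylbut-2-enoate. In the systematic names C7 = C3a, C8 = C4, C2 = C8, C5 = C11, C6 = C11a.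

Assumption: the C2 carbinol carbon made in step 13 is carried as a mixture of both epimers through step 20 (drawn without a descriptor, "RS" in names), because step 21 turns it into the ketone.

Assumption: 4-methyl-5,6-dihydro-2H-pyran-2-one, allyl 4-methoxyphenyl ether, ethyl 2-(hydroxymethyl)acrylate, tiglic acid and (+)-Ipc2BOMe are taken as catalogue compounds.

Abbreviations: TBS = tert-butyldimethylsilyl, TBSO = tert-butyldimethylsilyloxy, Ipc = isopinocampheyl.

**Route**

Step 1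
Reactants: 1 prop-2-yn-1-ol
Product: 3 (2Z)-3-iodo-2-methylprop-2-en-1-ol, via alkenylmagnesium alkoxide 2 (not isolated)
Conditions: MeMgBr (2.5 equiv), CuI (10 mol %), THF, 0 °C → rt; then I2, −20 °C → rt
Reagents that add atoms: methylmagnesium bromide, C[Mg]Br; iodine, II
Why: Copper-catalysed anti-carbomagnesiation of the propargylic alkoxide puts the methyl group on C2 and magnesium on C3 inside a five-membered magnesium chelate, so that iodinolysis with retention should give only the Z-iodide.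

Step 2
Reactants: 3 (2Z)-3-iodo-2-methylprop-2-en-1-ol
Product: 4 (2Z)-3-iodo-2-methylprop-2-enal
Conditions: MnO2, CH2Cl2, rt
Reagents that add atoms: none
Why: MnO2 oxidises the allylic alcohol to the enal under neutral heterogeneous conditions that should leave the Z-iodoalkene geometry intact.

Step 3
Reactants: 4 (2Z)-3-iodo-2-methylprop-2-enal; 5 1-methoxy-4-(prop-2-en-1-yloxy)benzene
Product: 9 (1Z,3S,4S)-1-iodo-4-(4-methoxyphenoxy)-2-methylhexa-1,5-dien-3-ol, via allyllithium 6 (not isolated), via allylborane 7 (not isolated), via borinate 8 (not isolated)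
Conditions: 5, s-BuLi, THF, −78 °C; (+)-Ipc2BOMe; BF3·OEt2; then 4, −78 °C; NaOH, H2O2, 0 °C → rt
Reagents that add atoms: none
Why: γ-Alkoxyallylboration with a diisopinocampheylborane (Brown type): the Z-configured γ-aryloxyallyl borane reacts through a closed chair (Zimmerman–Traxler) transition state to give the syn C5/C6 relationship, and the isopinocampheyl groups from (−)-α-pinene direct the allyl unit to the re face of the aldehyde, which should set 3S and 4S (C5 and C6) together.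

Step 4
Reactants: 9 (1Z,3S,4S)-1-iodo-4-(4-methoxyphenoxy)-2-methylhexa-1,5-dien-3-ol
Product: 10 tert-butyl{[(1Z,3S,4S)-1-iodo-4-(4-methoxyphenoxy)-2-methylhexa-1,5-dien-3-yl]oxy}dimethylsilane
Conditions: TBSOTf, 2,6-lutidine, CH2Cl2, −78 → 0 °C
Reagents that add atoms: tert-butyldimethylsilyl trifluoromethanesulfonate, CC(C)(C)[Si](C)(C)OS(=O)(=O)C(F)(F)F
Why: Silyl triflate silylation of the secondary allylic alcohol protects the C5 oxygen for the whole route without touching either stereocentre.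

Step 5
Reactants: 10 tert-butyl{[(1Z,3S,4S)-1-iodo-4-(4-methoxyphenoxy)-2-methylhexa-1,5-dien-3-yl]oxy}dimethylsilane
Product: 11 (3S,4S,5Z)-4-(TBSO)-6-iodo-5-methylhexa-1,5-dien-3-ol
Conditions: (NH4)2Ce(NO3)6, MeCN/H2O (4:1), 0 °C
Reagents that add atoms: none
Why: Oxidative dearylation of the 4-methoxyphenyl ether (single-electron oxidation to the quinone) should free the C6 hydroxyl without touching the silyl ether, the iodoalkene or either stereocentre.

Step 6
Reactants: 12 ethyl 2-(hydroxymethyl)prop-2-enoate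
Product: 13 ethyl 2-(TBSO-methyl)prop-2-enoate
Conditions: TBSCl, imidazole, CH2Cl2, rt
Reagents that add atoms: tert-butyldimethylsilyl chloride, CC(C)(C)[Si](C)(C)Cl
Why: Standard silylation of the primary allylic alcohol masks the future C13 oxygen.

Step 7
Reactants: 13 ethyl 2-(TBSO-methyl)prop-2-enoate
Product: 14 2-(TBSO-methyl)prop-2-enoic acid
Conditions: LiOH, THF/H2O, 0 °C → rt; then 1 M HCl to pH 4, 0 °C
Reagents that add atoms: lithium hydroxide, [Li+].[OH-]
Why: Saponification of the ethyl ester, which the primary silyl ether should tolerate with cold hydroxide and careful acidification.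

Step 8
Reactants: 11 (3S,4S,5Z)-4-(TBSO)-6-iodo-5-methylhexa-1,5-dien-3-ol; 14 2-(TBSO-methyl)prop-2-enoic acid
Product: 15 (3S,4S,5Z)-4-(TBSO)-6-iodo-5-methylhexa-1,5-dien-3-yl 2-(TBSO-methyl)prop-2-enoate
Conditions: EDC·HCl, DMAP, CH2Cl2, 0 °C → rt
Reagents that add atoms: none
Why: Carbodiimide (Steglich) esterification attaches C11, C12 and C13 to the C6 oxygen with retention at C6.

Step 9
Reactants: 15 (3S,4S,5Z)-4-(TBSO)-6-iodo-5-methylhexa-1,5-dien-3-yl 2-(TBSO-methyl)prop-2-enoate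
Product: 16 (5S)-3-(TBSO-methyl)-5-[(1S,2Z)-1-(TBSO)-3-iodo-2-methylprop-2-en-1-yl]furan-2(5H)-one (fragment B)
Conditions: second-generation Grubbs catalyst (5 mol %), CH2Cl2 (0.01 M), 40 °C
Reagents that add atoms: none
Why: Ring-closing metathesis between the monosubstituted C7 vinyl group and the 1,1-disubstituted acrylate olefin closes the five-membered lactone (ring A) with loss of ethene, the trisubstituted iodoalkene being too hindered and electron-poor to take part.

Step 10
Reactants: 17 4-methyl-5,6-dihydro-2H-pyran-2-one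
Product: 18 (2Z)-5-hydroxy-N-methoxy-N,3-dimethylpent-2-enamide
Conditions: MeNHOMe·HCl, i-PrMgCl, THF, −20 → 0 °C
Reagents that add atoms: N,O-dimethylhydroxylamine hydrochloride, CNOC.Cl
Why: Aminolysis of the lactone with the magnesium amide (Weinreb amide formation) opens the ring, whose endocyclic double bond fixes the Z geometry of the future C1=C10 olefin.

Step 11
Reactants: 18 (2Z)-5-hydroxy-N-methoxy-N,3-dimethylpent-2-enamide
Product: 19 (2Z)-5-(TBSO)-N-methoxy-N,3-dimethylpent-2-enamide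
Conditions: TBSCl, imidazole, DMF, 0 °C → rt
Reagents that add atoms: tert-butyldimethylsilyl chloride, CC(C)(C)[Si](C)(C)Cl
Why: Silylation of the primary alcohol prevents relactonisation and masks the future C8 oxygen.

Step 12
Reactants: 19 (2Z)-5-(TBSO)-N-methoxy-N,3-dimethylpent-2-enamide
Product: 20 (2Z)-5-(TBSO)-3-methylpent-2-enal (fragment A)
Conditions: i-Bu2AlH, THF, −78 °C; aqueous potassium sodium tartrate
Reagents that add atoms: none
Why: Hydride reduction of the Weinreb amide stops at the aldehyde through the chelated tetrahedral aluminate, and the cold neutral work-up should preserve the Z-enal.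

Step 13
Reactants: 16 fragment B; 20 fragment A
Product: 22 (5S)-3-(TBSO-methyl)-5-[(1S,2Z,4RS,5Z)-1,8-bis(TBSO)-4-hydroxy-2,6-dimethylocta-2,5-dien-1-yl]furan-2(5H)-one, via alkenylchromium 21 (not isolated)
Conditions: CrCl2 (6 equiv), NiCl2 (2 mol %), DMSO, rt; 20 (1.5 equiv)
Reagents that add atoms: none
Why: Nozaki–Hiyama–Kishi alkenylation: zerovalent nickel inserts into the C–I bond with retention of the Z geometry and the alkenyl chromium species adds only to the aldehyde, forming C2–C3; the new C2 carbinol forms without control and is later oxidised.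

Step 14
Reactants: 22 (5S)-3-(TBSO-methyl)-5-[(1S,2Z,4RS,5Z)-1,8-bis(TBSO)-4-hydroxy-2,6-dimethylocta-2,5-dien-1-yl]furan-2(5H)-one
Product: 23 (5S)-3-(TBSO-methyl)-5-[(1S,2Z,4RS,5Z)-1,4,8-tris(TBSO)-2,6-dimethylocta-2,5-dien-1-yl]furan-2(5H)-one
Conditions: TBSOTf, 2,6-lutidine, CH2Cl2, −78 °C
Reagents that add atoms: tert-butyldimethylsilyl trifluoromethanesulfonate, CC(C)(C)[Si](C)(C)OS(=O)(=O)C(F)(F)F
Why: Low-temperature silylation with a hindered base protects the doubly allylic C2 alcohol without ionising it.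

Step 15
Reactants: 23 (5S)-3-(TBSO-methyl)-5-[(1S,2Z,4RS,5Z)-1,4,8-tris(TBSO)-2,6-dimethylocta-2,5-dien-1-yl]furan-2(5H)-one
Product: 24 (5S)-5-[(1S,2Z,4RS,5Z)-1,4-bis(TBSO)-8-hydroxy-2,6-dimethylocta-2,5-dien-1-yl]-3-(hydroxymethyl)furan-2(5H)-one
Conditions: HF·pyridine, pyridine, THF, 0 °C
Reagents that add atoms: none
Why: Buffered fluoride cleaves the two primary silyl ethers (C13 and C8) much faster than the two secondary ones (C2 and C5).

Step 16
Reactants: 24 (5S)-5-[(1S,2Z,4RS,5Z)-1,4-bis(TBSO)-8-hydroxy-2,6-dimethylocta-2,5-dien-1-yl]-3-(hydroxymethyl)furan-2(5H)-one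
Product: 25 (5S)-3-(bromomethyl)-5-[(1S,2Z,4RS,5Z)-1,4-bis(TBSO)-8-hydroxy-2,6-dimethylocta-2,5-dien-1-yl]furan-2(5H)-one
Conditions: NBS, Me2S, CH2Cl2, −20 → 0 °C
Reagents that add atoms: N-bromosuccinimide, O=C1CCC(=O)N1Br
Why: Corey–Kim halogenation: bromide displaces the alkoxysulfonium group only at the activated allylic C13 position, whereas the alkoxysulfonium salt of the saturated C8 alcohol should revert to the alcohol on work-up.

Step 17
Reactants: 25 (5S)-3-(bromomethyl)-5-[(1S,2Z,4RS,5Z)-1,4-bis(TBSO)-8-hydroxy-2,6-dimethylocta-2,5-dien-1-yl]furan-2(5H)-one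
Product: 26 (5S)-3-(bromomethyl)-5-[(1S,2Z,4RS,5Z)-1,4-bis(TBSO)-2,6-dimethyl-8-oxoocta-2,5-dien-1-yl]furan-2(5H)-one
Conditions: Dess–Martin periodinane, NaHCO3, CH2Cl2, 0 °C; used at once
Reagents that add atoms: none
Why: Dess–Martin oxidation under bicarbonate buffer gives the β,γ-unsaturated aldehyde without acid or base strong enough to move the C1=C10 double bond into conjugation.

Step 18
Reactants: 26 (5S)-3-(bromomethyl)-5-[(1S,2Z,4RS,5Z)-1,4-bis(TBSO)-2,6-dimethyl-8-oxoocta-2,5-dien-1-yl]furan-2(5H)-one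
Product: 28 (3aR,4S,6Z,8RS,9Z,11S,11aS)-8,11-bis(TBSO)-4-hydroxy-6,10-dimethyl-3-methylidene-3a,4,5,8,11,11a-hexahydrocyclodeca[b]furan-2(3H)-one, via allylchromium 27 (not isolated)
Conditions: CrCl2 (10 equiv), THF, rt, 26 added over 12 h (final 0.002 M)
Reagents that add atoms: none
Why: CrCl2 reduces the allylic C13–Br bond by two single-electron transfers to the allyl chromium species 27 (trivalent chromium), which adds to the tethered C8 aldehyde through its γ-carbon C7 (SE2′) in a closed six-membered chair transition state, so that the C7–C8 bond forms while the ring double bond C11=C7 moves out to C11=C13 and the α-methylene lactone appears. The closest known reaction types are the Barbier and Nozaki–Hiyama–Kishi additions of 5-substituted 3-(bromomethyl)furan-2(5H)-ones to aldehydes and the CrCl2-mediated cyclisations of ω-formyl allylic bromides to ten-membered germacrane rings. One ring is closed, the ten-membered carbocycle (ring B), by an intramolecular carbonyl addition that is 10-exo-trig at the aldehyde and SE2′ at the allyl unit, and it is annulated onto the existing ring A. C7 is controlled by C6: the chain leaves C6 on one face of the flat butenolide and the aldehyde reaches C7 from the other face, which avoids an eclipsed C5–C6–C7–C8 array in the forming ring and should give the trans ring fusion (7R). C8 is controlled by the chair: C6 is locked by ring A in the position trans to C13 (pseudo-equatorial) and C9 takes the outward pseudo-equatorial site anti to C11, which should give the 8S alcohol with the hydroxyl trans to C11, the epimer that step 19 inverts. The step needs γ- over α-attack (secured by the cyclic transition state; α-attack would need a twelve-membered ring), aldehyde over lactone chemoselectivity (inherent to allyl chromium reagents) and ring closure over oligomerisation (secured by slow addition at high dilution and by the two Z-olefins, which fold the chain so that C8 lies near C7).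

Step 19
Reactants: 28 bicyclic 8S alcohol; 29 (2E)-2-methylbut-2-enoic acid
Product: 30 (3aR,4R,6Z,8RS,9Z,11S,11aS)-8,11-bis(TBSO)-6,10-dimethyl-3-methylidene-2-oxo-2,3,3a,4,5,8,11,11a-octahydrocyclodeca[b]furan-4-yl (2E)-2-methylbut-2-enoate
Conditions: 29, PPh3, DIAD, toluene, 0 °C → rt
Reagents that add atoms: none
Why: Mitsunobu esterification: the tiglate anion displaces the alkoxyphosphonium group at C8 by SN2 with inversion, so that 8S becomes the required 8R ester in the step that would otherwise be a plain acylation.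

Step 20
Reactants: 30 bis-silylated 8R tiglate
Product: 31 (3aR,4R,6Z,8RS,9Z,11S,11aS)-8,11-dihydroxy-6,10-dimethyl-3-methylidene-2-oxo-2,3,3a,4,5,8,11,11a-octahydrocyclodeca[b]furan-4-yl (2E)-2-methylbut-2-enoate
Conditions: HF·pyridine, THF, 0 °C → rt
Reagents that add atoms: none
Why: Acidic fluoride removes both secondary silyl ethers and should leave the tiglate, the α-methylene lactone and all stereocentres untouched.

Step 21
Reactants: 31 C2,C5-diol
Product: 32 (3aR,4R,6Z,9Z,11S,11aS)-11-hydroxy-6,10-dimethyl-3-methylidene-2,8-dioxo-2,3,3a,4,5,8,11,11a-octahydrocyclodeca[b]furan-4-yl (2E)-2-methylbut-2-enoate (target)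
Conditions: MnO2, CH2Cl2, rt
Reagents that add atoms: none
Why: MnO2 should oxidise the doubly allylic C2 carbinol (both epimers) to the cross-conjugated dienone much faster than the singly allylic C5 alcohol, which is deactivated by the neighbouring acyloxy-bearing C6 and, once the dienone exists, by conjugation.

**Compound list**

1 | prop-2-yn-1-ol | C#CCO | starting material
2 | bromomagnesium (2Z)-3-(bromomagnesio)-2-methylprop-2-en-1-olate | Br[Mg]OC/C(C)=C\[Mg]Br | intermediate
3 | (2Z)-3-iodo-2-methylprop-2-en-1-ol | OC/C(C)=C\I | intermediate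
4 | (2Z)-3-iodo-2-methylprop-2-enal | O=C/C(C)=C\I | intermediate
5 | 1-methoxy-4-(prop-2-en-1-yloxy)benzene (allyl 4-methoxyphenyl ether) | C=CCOc1ccc(OC)cc1 | starting material
6 | [(2Z)-3-(4-methoxyphenoxy)prop-2-en-1-yl]lithium | [Li]C/C=C\Oc1ccc(OC)cc1 | intermediate
7 | [(2Z)-3-(4-methoxyphenoxy)prop-2-en-1-yl]diisopinocampheylborane (Ipc from (−)-α-pinene) | COc1ccc(O/C=C\CB([C@H]2C[C@H]3C[C@@H]([C@@H]2C)C3(C)C)[C@H]2C[C@H]3C[C@@H]([C@@H]2C)C3(C)C)cc1 | intermediate
8 | (1Z,3S,4S)-1-iodo-4-(4-methoxyphenoxy)-2-methylhexa-1,5-dien-3-yl diisopinocampheylborinate | I/C=C(/C)[C@H](OB([C@H]1C[C@H]2C[C@@H]([C@@H]1C)C2(C)C)[C@H]1C[C@H]2C[C@@H]([C@@H]1C)C2(C)C)[C@@H](Oc1ccc(OC)cc1)C=C | intermediate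
9 | (1Z,3S,4S)-1-iodo-4-(4-methoxyphenoxy)-2-methylhexa-1,5-dien-3-ol | I/C=C(/C)[C@H](O)[C@@H](Oc1ccc(OC)cc1)C=C | intermediate
10 | tert-butyl{[(1Z,3S,4S)-1-iodo-4-(4-methoxyphenoxy)-2-methylhexa-1,5-dien-3-yl]oxy}dimethylsilane | I/C=C(/C)[C@H](O[Si](C)(C)C(C)(C)C)[C@@H](Oc1ccc(OC)cc1)C=C | intermediate
11 | (3S,4S,5Z)-4-(TBSO)-6-iodo-5-methylhexa-1,5-dien-3-ol | I/C=C(/C)[C@H](O[Si](C)(C)C(C)(C)C)[C@@H](O)C=C | intermediate
12 | ethyl 2-(hydroxymethyl)prop-2-enoate | C=C(CO)C(=O)OCC | starting material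
13 | ethyl 2-(TBSO-methyl)prop-2-enoate | C=C(CO[Si](C)(C)C(C)(C)C)C(=O)OCC | intermediate
14 | 2-(TBSO-methyl)prop-2-enoic acid | C=C(CO[Si](C)(C)C(C)(C)C)C(=O)O | intermediate
15 | (3S,4S,5Z)-4-(TBSO)-6-iodo-5-methylhexa-1,5-dien-3-yl 2-(TBSO-methyl)prop-2-enoate | I/C=C(/C)[C@H](O[Si](C)(C)C(C)(C)C)[C@@H](OC(=O)C(=C)CO[Si](C)(C)C(C)(C)C)C=C | intermediate
16 | (5S)-3-(TBSO-methyl)-5-[(1S,2Z)-1-(TBSO)-3-iodo-2-methylprop-2-en-1-yl]furan-2(5H)-one (fragment B) | O=C1O[C@@H](C=C1CO[Si](C)(C)C(C)(C)C)[C@@H](O[Si](C)(C)C(C)(C)C)/C(C)=C\I | intermediate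
17 | 4-methyl-5,6-dihydro-2H-pyran-2-one | CC1=CC(=O)OCC1 | starting material
18 | (2Z)-5-hydroxy-N-methoxy-N,3-dimethylpent-2-enamide | CON(C)C(=O)/C=C(/C)CCO | intermediate
19 | (2Z)-5-(TBSO)-N-methoxy-N,3-dimethylpent-2-enamide | CON(C)C(=O)/C=C(/C)CCO[Si](C)(C)C(C)(C)C | intermediate
20 | (2Z)-5-(TBSO)-3-methylpent-2-enal (fragment A) | O=C/C=C(/C)CCO[Si](C)(C)C(C)(C)C | intermediate
21 | alkenylchromium dichloride from 16 (trivalent chromium in place of iodine) | O=C1O[C@@H](C=C1CO[Si](C)(C)C(C)(C)C)[C@@H](O[Si](C)(C)C(C)(C)C)/C(C)=C\[Cr](Cl)Cl | intermediate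
22 | (5S)-3-(TBSO-methyl)-5-[(1S,2Z,4RS,5Z)-1,8-bis(TBSO)-4-hydroxy-2,6-dimethylocta-2,5-dien-1-yl]furan-2(5H)-one | O=C1O[C@@H](C=C1CO[Si](C)(C)C(C)(C)C)[C@@H](O[Si](C)(C)C(C)(C)C)/C(C)=C\C(O)/C=C(/C)CCO[Si](C)(C)C(C)(C)C | intermediate
23 | (5S)-3-(TBSO-methyl)-5-[(1S,2Z,4RS,5Z)-1,4,8-tris(TBSO)-2,6-dimethylocta-2,5-dien-1-yl]furan-2(5H)-one | O=C1O[C@@H](C=C1CO[Si](C)(C)C(C)(C)C)[C@@H](O[Si](C)(C)C(C)(C)C)/C(C)=C\C(O[Si](C)(C)C(C)(C)C)/C=C(/C)CCO[Si](C)(C)C(C)(C)C | intermediate
24 | (5S)-5-[(1S,2Z,4RS,5Z)-1,4-bis(TBSO)-8-hydroxy-2,6-dimethylocta-2,5-dien-1-yl]-3-(hydroxymethyl)furan-2(5H)-one | O=C1O[C@@H](C=C1CO)[C@@H](O[Si](C)(C)C(C)(C)C)/C(C)=C\C(O[Si](C)(C)C(C)(C)C)/C=C(/C)CCO | intermediate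
25 | (5S)-3-(bromomethyl)-5-[(1S,2Z,4RS,5Z)-1,4-bis(TBSO)-8-hydroxy-2,6-dimethylocta-2,5-dien-1-yl]furan-2(5H)-one | O=C1O[C@@H](C=C1CBr)[C@@H](O[Si](C)(C)C(C)(C)C)/C(C)=C\C(O[Si](C)(C)C(C)(C)C)/C=C(/C)CCO | intermediate
26 | (5S)-3-(bromomethyl)-5-[(1S,2Z,4RS,5Z)-1,4-bis(TBSO)-2,6-dimethyl-8-oxoocta-2,5-dien-1-yl]furan-2(5H)-one | O=C1O[C@@H](C=C1CBr)[C@@H](O[Si](C)(C)C(C)(C)C)/C(C)=C\C(O[Si](C)(C)C(C)(C)C)/C=C(/C)CC=O | intermediate
27 | allylchromium dichloride from 26 (trivalent chromium on C13 in place of bromine) | O=C1O[C@@H](C=C1C[Cr](Cl)Cl)[C@@H](O[Si](C)(C)C(C)(C)C)/C(C)=C\C(O[Si](C)(C)C(C)(C)C)/C=C(/C)CC=O | intermediate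
28 | (3aR,4S,6Z,8RS,9Z,11S,11aS)-8,11-bis(TBSO)-4-hydroxy-6,10-dimethyl-3-methylidene-3a,4,5,8,11,11a-hexahydrocyclodeca[b]furan-2(3H)-one (8S alcohol in the ring numbering of the remark) | C=C1C(=O)O[C@H]2[C@H]1[C@@H](O)C/C(C)=C\C(O[Si](C)(C)C(C)(C)C)/C=C(/C)[C@@H]2O[Si](C)(C)C(C)(C)C | intermediate
29 | (2E)-2-methylbut-2-enoic acid (tiglic acid) | OC(=O)/C(C)=C/C | starting material
30 | (3aR,4R,6Z,8RS,9Z,11S,11aS)-8,11-bis(TBSO)-6,10-dimethyl-3-methylidene-2-oxo-2,3,3a,4,5,8,11,11a-octahydrocyclodeca[b]furan-4-yl (2E)-2-methylbut-2-enoate | C=C1C(=O)O[C@H]2[C@H]1[C@H](OC(=O)/C(C)=C/C)C/C(C)=C\C(O[Si](C)(C)C(C)(C)C)/C=C(/C)[C@@H]2O[Si](C)(C)C(C)(C)C | intermediate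
31 | (3aR,4R,6Z,8RS,9Z,11S,11aS)-8,11-dihydroxy-6,10-dimethyl-3-methylidene-2-oxo-2,3,3a,4,5,8,11,11a-octahydrocyclodeca[b]furan-4-yl (2E)-2-methylbut-2-enoate | C=C1C(=O)O[C@H]2[C@H]1[C@H](OC(=O)/C(C)=C/C)C/C(C)=C\C(O)/C=C(/C)[C@@H]2O | intermediate
32 | (3aR,4R,6Z,9Z,11S,11aS)-11-hydroxy-6,10-dimethyl-3-methylidene-2,8-dioxo-2,3,3a,4,5,8,11,11a-octahydrocyclodeca[b]furan-4-yl (2E)-2-methylbut-2-enoate | C=C1C(=O)O[C@H]2[C@H]1[C@H](OC(=O)/C(C)=C/C)C/C(C)=C\C(=O)/C=C(/C)[C@@H]2O | target

**Step count and risks**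

Total step count: 21. Longest linear sequence: 16 steps (steps 1–5, 8, 9 and 13–21, from prop-2-yn-1-ol).

Steps most likely to fail:

1. Step 18 (key step). The allyl chromium species may be protonated or may add to a second molecule before ring closure (oligomerisation). The aldehyde may also be delivered to the lactone face that carries C5 (cis fusion). A boat-like transition state would give the 8R instead of the 8S alcohol; that outcome loses nothing, since the 8R alcohol can be acylated with retention as in the fallback to step 19. Fallback, which replaces the Barbier-type organochromium addition by a unimolecular thermal allylboration of an isolable allylboronate: it sets out from bromo alcohol 25. Miyaura-type borylation (B2pin2, Pd2(dba)3 cat., toluene/DMSO, 50 °C) should give the allylic pinacol boronate alcohol F1. Dess–Martin oxidation (NaHCO3, CH2Cl2, 0 °C) should give the boronate aldehyde F2. Heating F2 in toluene (0.005 M, 80 °C) should close ring B by intramolecular allylboration through the same chair to the cyclic pinacol borate F3 (not isolated), and aqueous work-up returns to alcohol 28.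

2. Step 19. Elimination across C8–C9 or C7–C8 may outrun substitution at the hindered ring carbinol, or acyl transfer with retention may compete. Fallback, which replaces SN2 inversion by an oxidation–reduction sequence: it sets out from alcohol 28. Dess–Martin oxidation (NaHCO3, CH2Cl2, 0 °C) should give the C8 ketone F4. Reduction with NaBH4 and CeCl3·7H2O (MeOH/THF, −78 °C) should deliver hydride anti to the C7–C11 bond and give the 8R alcohol F5. Esterification with tiglic acid 29 (2,4,6-trichlorobenzoyl chloride, Et3N, DMAP, toluene) returns to ester 30.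

3. Step 21. Oxidation may fail to discriminate between the C2 and C5 allylic carbinols, so that over-oxidation to an ene-dione erodes the material. Fallback, which oxidises C2 while C5 is still protected: it sets out from bis-silyl ether 30. DDQ (CH2Cl2/pH 7 buffer, 0 °C → rt) should abstract hydride only from the doubly allylic C2 silyl ether and give the dienone 5-O-TBS ether F6. HF·pyridine (THF, rt) then removes the remaining silyl group and returns to target 32.

**Further compounds**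

F1 | step 18 | (5S)-5-[(1S,2Z,4RS,5Z)-1,4-bis(TBSO)-8-hydroxy-2,6-dimethylocta-2,5-dien-1-yl]-3-[(4,4,5,5-tetramethyl-1,3,2-dioxaborolan-2-yl)methyl]furan-2(5H)-one | O=C1O[C@@H](C=C1CB2OC(C)(C)C(C)(C)O2)[C@@H](O[Si](C)(C)C(C)(C)C)/C(C)=C\C(O[Si](C)(C)C(C)(C)C)/C=C(/C)CCO
F2 | step 18 | (5S)-5-[(1S,2Z,4RS,5Z)-1,4-bis(TBSO)-2,6-dimethyl-8-oxoocta-2,5-dien-1-yl]-3-[(4,4,5,5-tetramethyl-1,3,2-dioxaborolan-2-yl)methyl]furan-2(5H)-one | O=C1O[C@@H](C=C1CB2OC(C)(C)C(C)(C)O2)[C@@H](O[Si](C)(C)C(C)(C)C)/C(C)=C\C(O[Si](C)(C)C(C)(C)C)/C=C(/C)CC=O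
F3 | step 18 | pinacol borate ester of alcohol 28 at the C8 oxygen (not isolated) | C=C1C(=O)O[C@H]2[C@H]1[C@@H](OB3OC(C)(C)C(C)(C)O3)C/C(C)=C\C(O[Si](C)(C)C(C)(C)C)/C=C(/C)[C@@H]2O[Si](C)(C)C(C)(C)C
F4 | step 19 | (3aS,6Z,8RS,9Z,11S,11aS)-8,11-bis(TBSO)-6,10-dimethyl-3-methylidene-3a,5,8,11,11a-pentahydrocyclodeca[b]furan-2,4(3H)-dione (C8 ketone) | C=C1C(=O)O[C@H]2[C@H]1C(=O)C/C(C)=C\C(O[Si](C)(C)C(C)(C)C)/C=C(/C)[C@@H]2O[Si](C)(C)C(C)(C)C
F5 | step 19 | (3aR,4R,6Z,8RS,9Z,11S,11aS)-8,11-bis(TBSO)-4-hydroxy-6,10-dimethyl-3-methylidene-3a,4,5,8,11,11a-hexahydrocyclodeca[b]furan-2(3H)-one (8R alcohol) | C=C1C(=O)O[C@H]2[C@H]1[C@H](O)C/C(C)=C\C(O[Si](C)(C)C(C)(C)C)/C=C(/C)[C@@H]2O[Si](C)(C)C(C)(C)C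
F6 | step 21 | (3aR,4R,6Z,9Z,11S,11aS)-11-(TBSO)-6,10-dimethyl-3-methylidene-2,8-dioxo-2,3,3a,4,5,8,11,11a-octahydrocyclodeca[b]furan-4-yl (2E)-2-methylbut-2-enoate | C=C1C(=O)O[C@H]2[C@H]1[C@H](OC(=O)/C(C)=C/C)C/C(C)=C\C(=O)/C=C(/C)[C@@H]2O[Si](C)(C)C(C)(C)C
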